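The bicyclic core is cut at the bond shared by both rings, between the ring-fusion methine C1 and the sp2 fusion carbon C5 (guaiane numbering, see remark), and at C6–C7. The trisubstituted C5=C6 alkene is exocyclic to the cyclopentane (ring A) and endocyclic in the cycloheptene (ring B). The cut turns it into a terminal alkyne on the quaternary C4, and turns C1/C10/C9/C8/C7 into an E-vinylcyclopropane. One rhodium-catalysed intramolecular (5+2) cycloaddition should then close rings A and B together, create C1 and carry the cyclopropane stereocentre into C7. The precursor is an acyclic 1,6-enyne. Its C4/C1′ stereodiad is set on a dihydrocoumarin template, and its cis-cyclopropane ester later becomes the hydroxyisopropyl group.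

Key step: step 9

Remark on numbering: the discussion uses guaiane numbers.
- C1 = ring-fusion CH; C2 and C3 = ring A CH2; C4 = quaternary carbon; C5 = sp2 fusion carbon; C6 = vinylic CH.
- C7 = CH bearing C11 (CMe2OH); C8 and C9 = ring B CH2; C10 = CHMe; C1′ = benzylic CH.
- In the azulene-based names, C1 = guaiane C4, C3a = C1, C4 = C10, C7 = C7, C8 = C6 and C8a = C5.

Assumption: in steps 3 and 4 the ligand antipode is the one that delivers the configuration drawn.

Step 1
Reactants: 1 cyclopropyl methyl ketone
Product: 2 2-cyclopropylbut-3-en-2-ol (racemic)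
Conditions: CH2=CHMgBr, THF, 0 °C
Reagents that add atoms: vinylmagnesium bromide, C=C[Mg]Br
Why: 1,2-addition of a vinyl Grignard reagent to a methyl ketone, giving a racemic carbinol centre that is destroyed again in step 2.

Step 2
Reactants: 2 2-cyclopropylbut-3-en-2-ol
Product: 3 (3E)-6-bromo-3-methylhexa-1,3-diene
Conditions: 48% aq HBr, 0 °C; chromatography on AgNO3-impregnated silica
Reagents that add atoms: hydrogen bromide, Br
Why: Julia olefin synthesis, in which the allyl-stabilised cyclopropylcarbinyl cation is opened irreversibly by bromide at a ring CH2 to the homoallylic bromide, the E alkene (chain trans to vinyl) being favoured and the Z isomer being removed by the silver-ion chromatography.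

Step 3
Reactants: 3 (3E)-6-bromo-3-methylhexa-1,3-diene
Product: 4 tert-butyl (1R,2S)-2-[(2E)-5-bromopent-2-en-2-yl]cyclopropane-1-carboxylate (cis)
Conditions: tert-butyl diazoacetate (slow addition), Co(L*) (5 mol %; divalent cobalt complex of a C2-symmetric salen ligand L* carrying axially chiral 2-phenylnaphthyl groups at C3 and C3′), N-methylimidazole (10 mol %), THF, rt
Reagents that add atoms: tert-butyl diazoacetate, CC(C)(C)OC(=O)C=[N+]=[N-]
Why: catalytic asymmetric metal-carbene cyclopropanation of the terminal, least hindered double bond of the conjugated diene, in which the cis-selective chiral salen ligand sets both new stereocentres (C7 and C9) and holds the ester cis to the alkenyl group.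

Step 4
Reactants: 5 5,7-dimethoxycoumarin
Product: 6 (4R)-5,7-dimethoxy-4-(2-methylpropyl)-3,4-dihydro-2H-chromen-2-one
Conditions: i-BuMgBr, CuBr·SMe2 (5 mol %), reversed Josiphos-type ferrocenyl diphosphine (6 mol %), t-BuOMe/CH2Cl2, −72 °C
Reagents that add atoms: isobutylmagnesium bromide, CC(C)C[Mg]Br
Why: copper-catalysed asymmetric conjugate addition of a Grignard reagent to a coumarin, in which the chiral diphosphine differentiates the two faces of the flat lactone and sets C1′.

Step 5
Reactants: 6 (4R)-5,7-dimethoxy-4-(2-methylpropyl)-3,4-dihydro-2H-chromen-2-one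
Product: 8 (3R,4R)-5,7-dimethoxy-3-methyl-4-(2-methylpropyl)-3,4-dihydro-2H-chromen-2-one (3,4-trans), via lithium enolate 7 (not isolated)
Conditions: LiN(SiMe3)2, THF, −78 °C; then MeI, −78 to −20 °C
Reagents that add atoms: iodomethane, CI
Why: lactone enolate alkylation in which methyl enters trans to the isobutyl group, although this centre is planarised again in step 6.

Step 6
Reactants: 8 (3R,4R)-5,7-dimethoxy-3-methyl-4-(2-methylpropyl)-3,4-dihydro-2H-chromen-2-one; 4 tert-butyl (1R,2S)-2-[(2E)-5-bromopent-2-en-2-yl]cyclopropane-1-carboxylate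
Product: 10 tert-butyl (1R,2S)-2-{(2E)-5-[(3R,4S)-5,7-dimethoxy-3-methyl-4-(2-methylpropyl)-2-oxo-3,4-dihydro-2H-chromen-3-yl]pent-2-en-2-yl}cyclopropane-1-carboxylate, via lithium enolate 9 (not isolated)
Conditions: LDA, THF, −78 °C; then 4, DMPU, Bu4NI (cat.), −78 to 0 °C
Reagents that add atoms: none
Why: SN2 alkylation of the fully substituted lactone enolate, in which the isobutyl group (held pseudoaxial by peri strain with the 5-methoxy group) shields one face, so the chain enters trans to it and sets the quaternary C4 with methyl cis to isobutyl.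

Step 7
Reactants: 10 quaternary lactone ester
Product: 11 tert-butyl (1R,2S)-2-{(2E)-5-[(3R,4S)-2-hydroxy-5,7-dimethoxy-3-methyl-4-(2-methylpropyl)-3,4-dihydro-2H-chromen-3-yl]pent-2-en-2-yl}cyclopropane-1-carboxylate (lactol, both anomers)
Conditions: DIBAL-H (1.1 equiv), toluene, −78 °C
Reagents that add atoms: none
Why: partial reduction of the activated aryl lactone to the lactol at low temperature, while the bulky and poorly electrophilic tert-butyl cyclopropanecarboxylate should remain untouched and no target stereocentre is affected.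

Step 8
Reactants: 11 lactol
Product: 13 tert-butyl (1R,2S)-2-[(2E,6R,7R)-6-ethynyl-6,9-dimethyl-7-(2,4,6-trimethoxyphenyl)dec-2-en-2-yl]cyclopropane-1-carboxylate, via phenol alkyne 12 (not isolated)
Conditions: Ohira–Bestmann reagent, K2CO3, MeOH, 0 °C to rt; then MeI, DMF, rt
Reagents that add atoms: dimethyl (1-diazo-2-oxopropyl)phosphonate, COP(=O)(OC)C(=[N+]=[N-])C(C)=O; iodomethane, CI
Why: Seyferth–Gilbert homologation (Ohira–Bestmann version) of the open hydroxy-aldehyde form of the lactol, whose α-carbon C4 has no hydrogen and cannot epimerise, followed by Williamson methylation of the released phenoxide in the same flask.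

Step 9
Reactants: 13 tert-butyl (1R,2S)-2-[(2E,6R,7R)-6-ethynyl-6,9-dimethyl-7-(2,4,6-trimethoxyphenyl)dec-2-en-2-yl]cyclopropane-1-carboxylate
Product: 14 tert-butyl (1R,3aR,7R)-1,4-dimethyl-1-[(1R)-3-methyl-1-(2,4,6-trimethoxyphenyl)butyl]-1,2,3,3a,6,7-hexahydroazulene-7-carboxylate
Conditions: [Rh(CO)2Cl]2 (5 mol %), ClCH2CH2Cl (0.02 M), 80 °C
Reagents that add atoms: none
Why: Monovalent rhodium coordinates the alkyne and the E-alkene of 13, opens the cyclopropane bond C9–C7 to a σ,π-allyl rhodacyclohexene, inserts the tethered alkyne at the allyl terminus C1 (forming C1–C5) and finally joins C6 to C7 by reductive elimination. This is the known rhodium-catalysed intramolecular vinylcyclopropane–alkyne (5+2) cycloaddition, here with a cyclopropane carrying an acceptor at its 2-position. Ring A closes in a 5-exo-dig sense (C1 attacks the inner alkyne carbon C5 across the three-atom tether C2–C3–C4) and ring B closes as the seven-membered (5+2) ring from C1=C10–C9–C8–C7 and C5≡C6, so C1–C5 ends as the bond common to both rings. C1 is the only new stereocentre: a cis C9=C10 bond in ring B can arise only from the rotamer in which the alkene lies over C8, so the metal and then C5 reach the alkene face dictated by C9 (S), and with the E geometry this gives (1R), a matched case because it also places C10 trans to the bulky side chain on C4. C7 is carried over with retention (Rh replaces C9, then C6 replaces Rh), which puts the ester on the face of H1. The step needs cleavage of C9–C7 and not of C9–C8: the cis ester blocks the rotamer required for C9–C8 cleavage, the vinyl-donor/ester-acceptor pair weakens C9–C7 and the carbonyl oxygen can guide the metal, while high dilution suppresses alkyne oligomerisation.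

Step 10
Reactants: 14 bicyclic diene ester
Product: 16 2-{(1R,3aR,7R)-1,4-dimethyl-1-[(1R)-3-methyl-1-(2,4,6-trimethoxyphenyl)butyl]-1,2,3,3a,6,7-hexahydroazulen-7-yl}propan-2-ol, via methyl ketone 15 (not isolated)
Conditions: MeLi, CeCl3, THF, −78 to 0 °C
Reagents that add atoms: methyllithium, C[Li]
Why: double addition of the weakly basic methylcerium reagent to the ester, which should avoid deprotonation of the allylic α-hydrogen at C7 and so keep both its configuration and the position of the C5=C6 bond.

Step 11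
Reactants: 16 diene tertiary alcohol
Product: 17 2-{(1R,3aR,4R,7R)-1,4-dimethyl-1-[(1R)-3-methyl-1-(2,4,6-trimethoxyphenyl)butyl]-1,2,3,3a,4,5,6,7-octahydroazulen-7-yl}propan-2-ol
Conditions: H2 (1 atm), [Ir(cod)(PCy3)(py)]PF6 (5 mol %), CH2Cl2, 0 °C to rt
Reagents that add atoms: none
Why: hydroxyl-directed homogeneous hydrogenation, in which the cationic iridium catalyst binds the C11 hydroxyl and delivers H2 to the face of the less hindered C9=C10 bond that carries this group and H1, setting C10 (R), while C5=C6 is shielded by the quaternary C4 and its side chain.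

Step 12
Reactants: 17 monoene tertiary alcohol
Product: 18 2-{(1R,3aR,4R,7R)-1-[(1R)-1-(3,5-dibromo-2,4,6-trimethoxyphenyl)-3-methylbutyl]-1,4-dimethyl-1,2,3,3a,4,5,6,7-octahydroazulen-7-yl}propan-2-ol
Conditions: NBS (2.05 equiv), CH2Cl2, −40 to 0 °C
Reagents that add atoms: N-bromosuccinimide, O=C1CCC(=O)N1Br
Why: electrophilic aromatic bromination of the two free positions of the trialkoxyarene, which should be far faster than attack on the hindered C5=C6 bond.

Step 13
Reactants: 18 dibromide
Product: 20 5-{(1R)-1-[(1R,3aR,4R,7R)-7-(2-hydroxypropan-2-yl)-1,4-dimethyl-1,2,3,3a,4,5,6,7-octahydroazulen-1-yl]-3-methylbutyl}-2,4,6-trimethoxybenzene-1,3-dicarbaldehyde, via trilithiated intermediate 19 (not isolated)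
Conditions: t-BuLi (5.5 equiv), THF, −78 °C; then DMF, −78 °C to rt; H2O
Reagents that add atoms: N,N-dimethylformamide, CN(C)C=O
Why: deprotonation of the alcohol and double bromine–lithium exchange, each aryllithium being stabilised by two flanking methoxy groups, followed by Bouveault-type formylation with DMF.

Step 14
Reactants: 20 trimethyl ether dialdehyde
Product: 21 5-{(1R)-1-[(1R,3aR,4R,7R)-7-(2-hydroxypropan-2-yl)-1,4-dimethyl-1,2,3,3a,4,5,6,7-octahydroazulen-1-yl]-3-methylbutyl}-2,4,6-trihydroxybenzene-1,3-dicarbaldehyde (target)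
Conditions: 4-MeC6H4SLi (excess), HMPA–toluene, 110 °C; then aq HCl
Reagents that add atoms: none
Why: SN2 demethylation of the three aryl methyl ethers by a soft thiolate, each methoxy group being activated by an ortho formyl group, under non-acidic conditions that the tertiary alcohol and the alkene should survive.

Compound list
1 | cyclopropyl methyl ketone | CC(=O)C1CC1 | starting material
2 | 2-cyclopropylbut-3-en-2-ol | CC(O)(C=C)C1CC1 | intermediate
3 | (3E)-6-bromo-3-methylhexa-1,3-diene | BrCC/C=C(\C)C=C | intermediate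
4 | tert-butyl (1R,2S)-2-[(2E)-5-bromopent-2-en-2-yl]cyclopropane-1-carboxylate | BrCC/C=C(\C)[C@H]1C[C@H]1C(=O)OC(C)(C)C | intermediate
5 | 5,7-dimethoxycoumarin | COc1cc(OC)c2C=CC(=O)Oc2c1 | starting material
6 | (4R)-5,7-dimethoxy-4-(2-methylpropyl)-3,4-dihydro-2H-chromen-2-one | CC(C)C[C@@H]1CC(=O)Oc2cc(OC)cc(OC)c12 | intermediate
7 | lithium enolate of 6 | CC(C)C[C@@H]1C=C(O[Li])Oc2cc(OC)cc(OC)c12 | intermediate
8 | (3R,4R)-5,7-dimethoxy-3-methyl-4-(2-methylpropyl)-3,4-dihydro-2H-chromen-2-one | CC(C)C[C@@H]1[C@@H](C)C(=O)Oc2cc(OC)cc(OC)c12 | intermediate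
9 | lithium enolate of 8 | CC(C)C[C@@H]1C(C)=C(O[Li])Oc2cc(OC)cc(OC)c12 | intermediate
10 | quaternary lactone ester (3R,4S; cyclopropane 1R,2S; 2E) | CC(C)C[C@@H]1[C@@](C)(CC/C=C(\C)[C@H]3C[C@H]3C(=O)OC(C)(C)C)C(=O)Oc2cc(OC)cc(OC)c12 | intermediate
11 | lactol of 10 (both anomers) | CC(C)C[C@@H]1[C@@](C)(CC/C=C(\C)[C@H]3C[C@H]3C(=O)OC(C)(C)C)C(O)Oc2cc(OC)cc(OC)c12 | intermediate
12 | tert-butyl (1R,2S)-2-[(2E,6R,7R)-6-ethynyl-7-(2-hydroxy-4,6-dimethoxyphenyl)-6,9-dimethyldec-2-en-2-yl]cyclopropane-1-carboxylate | CC(C)C[C@@H](c1c(O)cc(OC)cc1OC)[C@@](C)(CC/C=C(\C)[C@H]2C[C@H]2C(=O)OC(C)(C)C)C#C | intermediate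
13 | tert-butyl (1R,2S)-2-[(2E,6R,7R)-6-ethynyl-6,9-dimethyl-7-(2,4,6-trimethoxyphenyl)dec-2-en-2-yl]cyclopropane-1-carboxylate | CC(C)C[C@@H](c1c(OC)cc(OC)cc1OC)[C@@](C)(CC/C=C(\C)[C@H]2C[C@H]2C(=O)OC(C)(C)C)C#C | intermediate
14 | tert-butyl (1R,3aR,7R)-1,4-dimethyl-1-[(1R)-3-methyl-1-(2,4,6-trimethoxyphenyl)butyl]-1,2,3,3a,6,7-hexahydroazulene-7-carboxylate | CC(C)C[C@@H](c1c(OC)cc(OC)cc1OC)[C@@]1(C)CC[C@H]2C1=C[C@H](C(=O)OC(C)(C)C)CC=C2C | intermediate
15 | methyl ketone at C7 (1R,3aR,7R) | CC(C)C[C@@H](c1c(OC)cc(OC)cc1OC)[C@@]1(C)CC[C@H]2C1=C[C@H](C(C)=O)CC=C2C | intermediate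
16 | diene tertiary alcohol (1R,3aR,7R) | CC(C)C[C@@H](c1c(OC)cc(OC)cc1OC)[C@@]1(C)CC[C@H]2C1=C[C@H](C(C)(C)O)CC=C2C | intermediate
17 | monoene tertiary alcohol (1R,3aR,4R,7R) | CC(C)C[C@@H](c1c(OC)cc(OC)cc1OC)[C@@]1(C)CC[C@H]2C1=C[C@H](C(C)(C)O)CC[C@H]2C | intermediate
18 | 3,5-dibromoaryl derivative of 17 | CC(C)C[C@@H](c1c(OC)c(Br)c(OC)c(Br)c1OC)[C@@]1(C)CC[C@H]2C1=C[C@H](C(C)(C)O)CC[C@H]2C | intermediate
19 | 3,5-dilithioaryl lithium alkoxide | CC(C)C[C@@H](c1c(OC)c([Li])c(OC)c([Li])c1OC)[C@@]1(C)CC[C@H]2C1=C[C@H](C(C)(C)O[Li])CC[C@H]2C | intermediate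
20 | trimethyl ether dialdehyde | CC(C)C[C@@H](c1c(OC)c(C=O)c(OC)c(C=O)c1OC)[C@@]1(C)CC[C@H]2C1=C[C@H](C(C)(C)O)CC[C@H]2C | intermediate
21 | CNP0281883.1 | CC(C)C[C@@H](c1c(O)c(C=O)c(O)c(C=O)c1O)[C@@]1(C)CC[C@H]2C1=C[C@H](C(C)(C)O)CC[C@H]2C | target

Total step count: 14. Longest linear sequence: 12 steps (steps 1–3 and 6–14).

Steps most likely to fail

1. Step 9 (key step).
- What may go wrong: rhodium may insert into the less substituted C9–C8 bond. Alternatively the crowded cis-cyclopropane may open slowly, and β-hydride elimination to acyclic trienes may compete.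
- Fallback, from 13 back to 14:
  - KOt-Bu in t-BuOH/THF should epimerise the ester-bearing carbon to the thermodynamically preferred trans-cyclopropane ester F1. The propargylic carbon is quaternary, so the alkyne cannot migrate.
  - For trans vinylcyclopropanes with a 2-acceptor, acceptor-directed cleavage of the more substituted bond by [Rh(CO)2Cl]2 is established. C9 is unchanged, so the cycloaddition should still give the correct C1 and deliver the C7-epimeric cycloadduct F2.
  - LDA then gives the extended lithium enolate F3. Kinetic α-protonation (AcOH, −78 °C) from the face opposite to the side chain on C4 should correct C7 and give 14.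

2. Step 3.
- What may go wrong: cis selectivity and enantioselectivity may erode on this 2-substituted diene, or the carbene may attack the trisubstituted double bond.
- Fallback, from 3 back to 4: asymmetric catalysis is replaced by separation. Rh2(OAc)4-catalysed addition of tert-butyl diazoacetate to 3 runs without stereocontrol. Chromatography removes the trans isomers and leaves the racemic cis ester F4. Preparative chromatography on a chiral stationary phase then separates its enantiomers and gives 4.

3. Step 11.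
- What may go wrong: C5=C6 may be over-reduced, C9=C10 may migrate into conjugation, or facial selectivity may be poor if the tertiary hydroxyl binds the metal weakly.

Further compounds
F1 | step 9 | tert-butyl (1S,2S)-2-[(2E,6R,7R)-6-ethynyl-6,9-dimethyl-7-(2,4,6-trimethoxyphenyl)dec-2-en-2-yl]cyclopropane-1-carboxylate (trans) | CC(C)C[C@@H](c1c(OC)cc(OC)cc1OC)[C@@](C)(CC/C=C(\C)[C@H]2C[C@@H]2C(=O)OC(C)(C)C)C#C
F2 | step 9 | tert-butyl (1R,3aR,7S)-1,4-dimethyl-1-[(1R)-3-methyl-1-(2,4,6-trimethoxyphenyl)butyl]-1,2,3,3a,6,7-hexahydroazulene-7-carboxylate | CC(C)C[C@@H](c1c(OC)cc(OC)cc1OC)[C@@]1(C)CC[C@H]2C1=C[C@@H](C(=O)OC(C)(C)C)CC=C2C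
F3 | step 9 | extended lithium enolate of F2 | CC(C)C[C@@H](c1c(OC)cc(OC)cc1OC)[C@@]1(C)CC[C@H]2C1=CC(=C(O[Li])OC(C)(C)C)CC=C2C
F4 | step 3 | racemic cis tert-butyl 2-[(2E)-5-bromopent-2-en-2-yl]cyclopropane-1-carboxylate | BrCC/C=C(\C)[C@H]1C[C@H]1C(=O)OC(C)(C)C.BrCC/C=C(\C)[C@@H]1C[C@@H]1C(=O)OC(C)(C)C
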